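**Retrosynthetic overview**
- The C6 ester is made last from the C6 alcohol and (2S,3S)-2,3-dimethyloxirane-2-carboxylic acid; the C11=C13 methylene is unveiled from an α-phosphono lactone by Horner–Wadsworth–Emmons reaction with formaldehyde.
- The strategy rests on the olefin C2=C3(–O) of the 3(2H)-furanone ring, whose oxygen-bearing C3 is bonded to vinylic C4 of the Z C4=C5 olefin: C3–C4 is cut as an intramolecular Heck bond between a Z C4 vinyl iodide and the furanone C3–H.
- The furanone ring comes from a C1 ethynyl ketone and the C10 hydroxyl; the Z vinyl iodide and the C6 carbinol come from a C6 propynyl ketone by hydroiodination and Felkin reduction.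
- The γ-lactone with C7 and C8 comes from an Evans syn-aldol of a succinate imide with a C8 aldehyde followed by lactonisation; C10 is taken from (R)-citramalic acid.
- Ring order: γ-lactone first, furanone second, nine-membered oxacycle (ten-membered carbocycle) last.

Key step: step 16

Remark: atoms carry germacranolide numbers (C1 furanone ketone, C2=C3–O, C4(Me)=C5, C6 carbinol, C7, C8 lactone carbinol, C9H2, C10 quaternary, C11/C12 lactone α-carbon and carbonyl, C13 methylene); the labile C11 phosphonate centre is drawn as the trans epimer, and either epimer converges in step 17.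

**Route**

Step 1
Reactants: 1 (R)-citramalic acid
Product: 2 (R)-2-(2,2,4-trimethyl-5-oxo-1,3-dioxolan-4-yl)acetic acid
Conditions: Me2C(OMe)2, TsOH·H2O (cat.), CH2Cl2, rt
Reagents that add atoms: 2,2-dimethoxypropane COC(C)(C)OC
Why: Acid-catalysed acetal exchange ties the tertiary hydroxyl and the adjacent carboxyl into the five-membered 1,3-dioxolan-4-one, which leaves only the CH2CO2H arm free and does not touch the stereocentre.

Step 2
Reactants: 2 dioxolanone acid
Product: 4 (3R)-3-hydroxy-3-methyloxolan-2-one, via dioxolanone alcohol 3 (not isolated)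
Conditions: BH3·SMe2, THF, 0 °C to rt; MeOH; then TsOH·H2O (cat.), CH2Cl2, rt
Reagents that add atoms: none
Why: Borane reduces the free carboxylic acid chemoselectively and the primary alcohol then transacylates onto the activated dioxolanone (acid-catalysed lactonisation with loss of acetone), so C8 reaches the alcohol level while C1 stays an acyl group.

Step 3
Reactants: 4 hydroxy lactone
Product: 5 (3R)-3-methyl-3-(triethylsilyloxy)oxolan-2-one
Conditions: Et3SiOTf, 2,6-lutidine, CH2Cl2, −78 to 0 °C
Reagents that add atoms: triethylsilyl trifluoromethanesulfonate CC[Si](CC)(CC)OS(=O)(=O)C(F)(F)F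
Why: Silyl triflate silylation protects the hindered tertiary alcohol so that it cannot quench the boron and lithium enolates used later.

Step 4
Reactants: 5 silyloxy lactone
Product: 6 (2R)-4-hydroxy-N-methoxy-N,2-dimethyl-2-(triethylsilyloxy)butanamide
Conditions: MeNHOMe·HCl, AlMe3, CH2Cl2, 0 °C to rt; cold 0.5 M HCl work-up
Reagents that add atoms: N,O-dimethylhydroxylamine hydrochloride CNOC.Cl
Why: Weinreb aminolysis of the lactone by the aluminium amide opens the ring to the C1 Weinreb amide (the later acyl acceptor for the furanone carbons) and frees the C8 alcohol.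

Step 5
Reactants: 6 hydroxy Weinreb amide
Product: 7 (2R)-N-methoxy-N,2-dimethyl-4-oxo-2-(triethylsilyloxy)butanamide
Conditions: Dess–Martin periodinane, NaHCO3, CH2Cl2, 0 °C to rt
Reagents that add atoms: none
Why: Dess–Martin oxidation of the primary alcohol, run at once so that the γ-hydroxy amide cannot revert to the lactone, gives a β-silyloxy aldehyde that has no epimerisable centre.

Step 6
Reactants: 8 (4R)-4-benzyl-1,3-oxazolidin-2-one + 9 methyl 4-chloro-4-oxobutanoate
Product: 10 methyl 4-[(4R)-4-benzyl-2-oxo-1,3-oxazolidin-3-yl]-4-oxobutanoate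
Conditions: n-BuLi, THF, −78 °C; then 9, −78 to 0 °C
Reagents that add atoms: none
Why: N-acylation of the lithiated oxazolidinone with the acid chloride is the standard preparation of an Evans imide.

Step 7
Reactants: 10 succinate imide + 7 aldehyde
Product: 12 syn-aldol adduct (7R,8S,10R; C6 imide; C12 methyl ester; free C8 OH; C10 OSiEt3; C1 Weinreb amide), via Z-boron enolate 11 (not isolated)
Conditions: n-Bu2BOTf, i-Pr2NEt, CH2Cl2, −78 to 0 °C; then 7, −78 to 0 °C; pH 7 buffer, MeOH, 30% H2O2, 0 °C
Reagents that add atoms: none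
Why: In this Evans syn-aldol reaction the Z-boron enolate reacts through a Zimmerman–Traxler chair on the face opposite the benzyl group of the (R)-auxiliary, which sets C7 and C8 (7R,8S) independently of the remote C10 centre.

Step 8
Reactants: 12 aldol adduct
Product: 14 trans-lactone acid (7R,8S,10R; 8,12-lactone carrying the C6 carboxylic acid), via hydroxy diacid 13 (not isolated)
Conditions: LiOH, 30% H2O2, THF/H2O, 0 °C to rt; Na2SO3; then 1 M HCl to pH 2, rt
Reagents that add atoms: hydrogen peroxide OO
Why: Hydroperoxide cleaves the imide at the exocyclic carbonyl (Evans LiOOH cleavage) while hydroxide saponifies the methyl ester, and on acidification the γ-hydroxy acid closes to the five-membered lactone, which is trans because it derives from the syn aldol.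

Step 9
Reactants: 14 lactone acid
Product: 16 C6 but-2-ynoyl lactone (ynone; 7R,8S,10R), via acid chloride 15 (not isolated)
Conditions: Me2C=C(Cl)NMe2, CH2Cl2, 0 °C to rt; then propyne, PdCl2(PPh3)2 (cat.), CuI (cat.), Et3N, THF, rt
Reagents that add atoms: propyne CC#C
Why: Neutral acid chloride formation followed by acyl Sonogashira coupling gives the ynone without touching the lactone or the Weinreb amide, and any enolisation at C7 can only return the favoured trans arrangement.

Step 10
Reactants: 16 ynone
Product: 17 (Z)-β-iodoenone (C6 ketone; C5H=C4(Me)I with iodine cis to C6; 7R,8S,10R)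
Conditions: NaI, AcOH, rt
Reagents that add atoms: sodium iodide [Na+].[I-]
Why: Conjugate hydroiodination of an ynone (iodide adds at C4 and the allenol is protonated anti to iodine) gives the Z β-iodoenone kinetically, which fixes both the position of the iodine and the C4=C5 geometry.

Step 11
Reactants: 17 iodoenone
Product: 18 (6R)-allylic alcohol (Z vinyl iodide; 7S,8S,10R by priority change only)
Conditions: NaBH4, CeCl3·7H2O, MeOH, −78 °C
Reagents that add atoms: none
Why: In this Luche 1,2-reduction hydride is expected to add under Felkin–Anh control anti to the C7–C8 bond (the larger ring branch), which gives the 6R carbinol that the target needs.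

Step 12
Reactants: 18 allylic alcohol
Product: 19 C6 tert-butyldimethylsilyl ether (6R,7R,8S,10R)
Conditions: t-BuMe2SiOTf, 2,6-lutidine, CH2Cl2, −78 to 0 °C
Reagents that add atoms: tert-butyldimethylsilyl trifluoromethanesulfonate CC(C)(C)[Si](C)(C)OS(=O)(=O)C(F)(F)F
Why: Silyl triflate protection of the hindered allylic alcohol is done at once to block translactonisation to the 6,12-olide and to carry C6–O through the base and organometallic steps.

Step 13
Reactants: 19 silyl ether lactone
Product: 21 C11 diethyl phosphonate (α-phosphono lactone; 6R,7R,8S,10R,11R), via phosphonite 20 (not isolated)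
Conditions: LiN(i-Pr)2, THF, −78 °C (short); ClP(OEt)2, −78 °C to rt; then 30% H2O2, 0 °C
Reagents that add atoms: diethyl chlorophosphite CCOP(Cl)OCC; hydrogen peroxide OO
Why: Kinetic lactone enolate formation, C-phosphinylation with the soft trivalent phosphorus chloride and oxidation (the phosphite-trapping route to α-phosphono lactones) install the masked methylene anti to the C7 side chain, and the cold enolate is trapped before it can attack the hindered Weinreb amide.

Step 14
Reactants: 21 phosphono lactone Weinreb amide
Product: 22 C1 ethynyl ketone (C10 OSiEt3; other groups unchanged)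
Conditions: HC≡CMgBr (excess), THF, 0 °C to rt; aq. NH4Cl
Reagents that add atoms: ethynylmagnesium bromide C#C[Mg]Br
Why: The first equivalent of Grignard reagent turns the acidic α-phosphono lactone into its unreactive enolate and a further equivalent adds once to the Weinreb amide through the stable chelate (Weinreb ketone synthesis), which gives the terminal ynone on work-up.

Step 15
Reactants: 22 ethynyl ketone
Product: 25 furanone vinyl iodide (2-methyl-3(2H)-furanone unsubstituted at C3; C6 OTBS; Z C4 vinyl iodide; C11 phosphonate; 6R,7R,8S,10R,11R), via silyloxy enaminone 23 (not isolated), via hydroxy enaminone 24 (not isolated)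
Conditions: Et2NH, THF, 0 °C; then HF·pyridine, pyridine, THF, 0 °C to rt
Reagents that add atoms: none
Why: Diethylamine adds to the ynone to give the vinylogous amide, fluoride then frees the tertiary hydroxyl from its triethylsilyl ether faster than it attacks the secondary tert-butyldimethylsilyl ether, and the acidic medium closes the hydroxy enaminone to the furanone with loss of diethylamine (the known enaminone-to-furanone cyclisation).

Step 16
Reactants: 25 furanone vinyl iodide
Product: 26 furanone-bridged macrocycle (C3–C4 bond; C2=C3–C4=C5 dienone; C6 OTBS; C11 phosphonate; 4Z,6S,7R,8S,10R,11R)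
Conditions: Pd(OAc)2 (20 mol%), PPh3 (40 mol%), Ag2CO3 (2 equiv), MeCN, 70 °C, 1 mM, slow addition
Reagents that add atoms: none
Why: Proposed new method: PPh3 reduces Pd(OAc)2 to zerovalent palladium, which inserts into the C4–I bond with retention of the Z geometry, and Ag2CO3 removes iodide so that the cationic vinylpalladium binds the furanone C2=C3 bond and adds across it syn, carbon to C3 and palladium to C2. The C-bound palladium enolate so formed is expected to change face through its O-bound form, and syn β-hydride elimination of the C3 hydrogen then restores the furanone and returns zerovalent palladium after loss of HI to the carbonate. The closest known reaction types are intramolecular Heck macrocyclisations of vinyl iodides and the palladium-catalysed alkenylation and arylation of chromones and other cyclic β-alkoxy enones at the oxygen-bearing carbon. The closure forms the nine-membered oxacycle in a 9-exo-trig sense through the C10–O tether (10-endo-trig if counted through C1 and C2), and no stereocentre is made because C3 stays trigonal and the C4=C5 geometry is carried over from the iodide. The step needs C3 rather than C2 regioselectivity, which the substrate secures because C3 is both the β-carbon of the enone and the α-carbon of the enol ether, and it needs ring closure rather than oligomerisation, which is served by high dilution and by the Z olefin and trans lactone that turn the two ends toward each other. The C13 methylene is held back as the C11 phosphonate so that no five- or six-membered carbopalladation onto an acrylate can compete, and the weak heterogeneous base should leave the C11–H intact.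

Step 17
Reactants: 26 phosphono macrocycle
Product: 27 α-methylene lactone silyl ether (4Z,6S,7R,8S,10R)
Conditions: 37% aq. CH2O, K2CO3, THF, 0 °C to rt
Reagents that add atoms: formaldehyde C=O
Why: Horner–Wadsworth–Emmons olefination of the α-phosphono lactone with formaldehyde under mild carbonate base is a standard way to unveil an α-methylene-γ-butyrolactone, and it erases the C11 centre.

Step 18
Reactants: 27 silyl ether
Product: 28 C6 alcohol (4Z,6S,7S,8S,10R; 7S by priority change only)
Conditions: HF·pyridine, pyridine, THF, 0 °C to rt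
Reagents that add atoms: none
Why: Buffered acidic fluoride desilylation removes the secondary silyl ether while tolerating the two Michael acceptors, and the exposure is kept short so that the lactone does not migrate to O6.

Step 19
Reactants: 29 angelic acid
Product: 30 (Z)-2-methylbut-2-en-1-ol
Conditions: LiAlH4, Et2O, 0 °C
Reagents that add atoms: none
Why: Hydride reduction of the conjugated acid at low temperature gives the allylic alcohol with the Z geometry retained.

Step 20
Reactants: 30 (Z)-allylic alcohol
Product: 31 [(2R,3S)-2,3-dimethyloxiran-2-yl]methanol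
Conditions: Ti(Oi-Pr)4 (cat.), D-(−)-diethyl tartrate (cat.), t-BuOOH, 4 Å sieves, CH2Cl2, −20 °C
Reagents that add atoms: tert-butyl hydroperoxide CC(C)(C)OO
Why: In this Sharpless asymmetric epoxidation the D-(−)-tartrate complex delivers oxygen to the face that gives the (2R,3S)-epoxy alcohol, and the cis relation of C3–Me and CH2OH follows from the Z alkene.

Step 21
Reactants: 31 epoxy alcohol
Product: 32 (2S,3S)-2,3-dimethyloxirane-2-carboxylic acid
Conditions: TEMPO (cat.), PhI(OAc)2, MeCN/H2O, rt
Reagents that add atoms: water O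
Why: Oxoammonium (TEMPO) oxidation takes the primary alcohol through the aldehyde hydrate to the acid without touching the epoxide, and the descriptor at C2 changes only because of the new priority.

Step 22
Reactants: 32 epoxy acid + 28 C6 alcohol
Product: 34 target CNP0258430.4, via mixed anhydride 33 (not isolated)
Conditions: 2,4,6-Cl3C6H2COCl, Et3N, toluene, rt; then 28, DMAP, rt
Reagents that add atoms: none
Why: In this Yamaguchi esterification DMAP attacks the mixed anhydride at the aliphatic carbonyl and the acylpyridinium acylates the C6 hydroxyl with retention at every centre.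

**Compound list**

1 | (R)-citramalic acid | C[C@@](O)(CC(=O)O)C(=O)O | starting material
2 | (R)-2-(2,2,4-trimethyl-5-oxo-1,3-dioxolan-4-yl)acetic acid | C[C@]1(CC(=O)O)OC(C)(C)OC1=O | intermediate
3 | (R)-5-(2-hydroxyethyl)-2,2,5-trimethyl-1,3-dioxolan-4-one | C[C@]1(CCO)OC(C)(C)OC1=O | intermediate (not isolated)
4 | (3R)-3-hydroxy-3-methyloxolan-2-one | C[C@@]1(O)CCOC1=O | intermediate
5 | (3R)-3-methyl-3-(triethylsilyloxy)oxolan-2-one | C[C@@]1(O[Si](CC)(CC)CC)CCOC1=O | intermediate
6 | (2R)-4-hydroxy-N-methoxy-N,2-dimethyl-2-(triethylsilyloxy)butanamide | OCC[C@@](C)(O[Si](CC)(CC)CC)C(=O)N(C)OC | intermediate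
7 | (2R)-N-methoxy-N,2-dimethyl-4-oxo-2-(triethylsilyloxy)butanamide | O=CC[C@@](C)(O[Si](CC)(CC)CC)C(=O)N(C)OC | intermediate
8 | (4R)-4-benzyl-1,3-oxazolidin-2-one | O=C1N[C@H](Cc2ccccc2)CO1 | starting material
9 | methyl 4-chloro-4-oxobutanoate | COC(=O)CCC(=O)Cl | starting material
10 | methyl 4-[(4R)-4-benzyl-2-oxo-1,3-oxazolidin-3-yl]-4-oxobutanoate | COC(=O)CCC(=O)N1[C@H](Cc2ccccc2)COC1=O | intermediate
11 | dibutylboron Z-enolate of 10 | COC(=O)C/C=C(\OB(CCCC)CCCC)N1[C@H](Cc2ccccc2)COC1=O | intermediate (not isolated)
12 | syn-aldol adduct (7R,8S,10R) | COC(=O)C[C@@H](C(=O)N1[C@H](Cc2ccccc2)COC1=O)[C@@H](O)C[C@@](C)(O[Si](CC)(CC)CC)C(=O)N(C)OC | intermediate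
13 | hydroxy diacid (7R,8S,10R) | OC(=O)C[C@@H](C(=O)O)[C@@H](O)C[C@@](C)(O[Si](CC)(CC)CC)C(=O)N(C)OC | intermediate (not isolated)
14 | trans-lactone C6 acid (7R,8S,10R) | O=C1C[C@@H](C(=O)O)[C@H](C[C@@](C)(O[Si](CC)(CC)CC)C(=O)N(C)OC)O1 | intermediate
15 | lactone C6 acid chloride | O=C1C[C@@H](C(=O)Cl)[C@H](C[C@@](C)(O[Si](CC)(CC)CC)C(=O)N(C)OC)O1 | intermediate (not isolated)
16 | C6 but-2-ynoyl lactone (7R,8S,10R) | O=C1C[C@@H](C(=O)C#CC)[C@H](C[C@@](C)(O[Si](CC)(CC)CC)C(=O)N(C)OC)O1 | intermediate
17 | (Z)-β-iodoenone (7R,8S,10R) | O=C1C[C@@H](C(=O)/C=C(C)\I)[C@H](C[C@@](C)(O[Si](CC)(CC)CC)C(=O)N(C)OC)O1 | intermediate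
18 | (6R)-allylic alcohol, Z vinyl iodide (6R,7S,8S,10R) | O=C1C[C@@H]([C@@H](O)/C=C(C)\I)[C@H](C[C@@](C)(O[Si](CC)(CC)CC)C(=O)N(C)OC)O1 | intermediate
19 | C6 tert-butyldimethylsilyl ether (6R,7R,8S,10R) | O=C1C[C@@H]([C@@H](O[Si](C)(C)C(C)(C)C)/C=C(C)\I)[C@H](C[C@@](C)(O[Si](CC)(CC)CC)C(=O)N(C)OC)O1 | intermediate
20 | C11 diethyl phosphonite | O=C1[C@H](P(OCC)OCC)[C@@H]([C@@H](O[Si](C)(C)C(C)(C)C)/C=C(C)\I)[C@H](C[C@@](C)(O[Si](CC)(CC)CC)C(=O)N(C)OC)O1 | intermediate (not isolated)
21 | C11 diethyl phosphonate, C1 Weinreb amide (6R,7R,8S,10R,11R) | O=C1[C@H](P(=O)(OCC)OCC)[C@@H]([C@@H](O[Si](C)(C)C(C)(C)C)/C=C(C)\I)[C@H](C[C@@](C)(O[Si](CC)(CC)CC)C(=O)N(C)OC)O1 | intermediate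
22 | C1 ethynyl ketone (6R,7R,8S,10R,11R) | O=C1[C@H](P(=O)(OCC)OCC)[C@@H]([C@@H](O[Si](C)(C)C(C)(C)C)/C=C(C)\I)[C@H](C[C@@](C)(O[Si](CC)(CC)CC)C(=O)C#C)O1 | intermediate
23 | (E)-β-diethylamino enone, C10 OSiEt3 | O=C1[C@H](P(=O)(OCC)OCC)[C@@H]([C@@H](O[Si](C)(C)C(C)(C)C)/C=C(C)\I)[C@H](C[C@@](C)(O[Si](CC)(CC)CC)C(=O)/C=C/N(CC)CC)O1 | intermediate (not isolated)
24 | (E)-β-diethylamino enone, C10 OH | O=C1[C@H](P(=O)(OCC)OCC)[C@@H]([C@@H](O[Si](C)(C)C(C)(C)C)/C=C(C)\I)[C@H](C[C@@](C)(O)C(=O)/C=C/N(CC)CC)O1 | intermediate (not isolated)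
25 | furanone vinyl iodide, Heck precursor (6R,7R,8S,10R,11R) | O=C1[C@H](P(=O)(OCC)OCC)[C@@H]([C@@H](O[Si](C)(C)C(C)(C)C)/C=C(C)\I)[C@H](C[C@@]2(C)OC=CC2=O)O1 | intermediate
26 | furanone-bridged macrocycle, Heck product (4Z,6S,7R,8S,10R,11R) | CCOP(=O)(OCC)[C@H]1C(=O)O[C@H]2C[C@@]3(C)OC(=CC3=O)/C(C)=C\[C@H](O[Si](C)(C)C(C)(C)C)[C@H]12 | intermediate
27 | α-methylene lactone, C6 OTBS (4Z,6S,7R,8S,10R) | C=C1C(=O)O[C@H]2C[C@@]3(C)OC(=CC3=O)/C(C)=C\[C@H](O[Si](C)(C)C(C)(C)C)[C@H]12 | intermediate
28 | α-methylene lactone, C6 OH (4Z,6S,7S,8S,10R) | C=C1C(=O)O[C@H]2C[C@@]3(C)OC(=CC3=O)/C(C)=C\[C@H](O)[C@H]12 | intermediate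
29 | angelic acid | C/C=C(/C)C(=O)O | starting material
30 | (Z)-2-methylbut-2-en-1-ol | C/C=C(/C)CO | intermediate
31 | [(2R,3S)-2,3-dimethyloxiran-2-yl]methanol | OC[C@@]1(C)O[C@H]1C | intermediate
32 | (2S,3S)-2,3-dimethyloxirane-2-carboxylic acid | OC(=O)[C@@]1(C)O[C@H]1C | intermediate
33 | (2S,3S)-2,3-dimethyloxirane-2-carboxylic 2,4,6-trichlorobenzoic anhydride | O=C(OC(=O)[C@@]1(C)O[C@H]1C)c1c(Cl)cc(Cl)cc1Cl | intermediate (not isolated)
34 | CNP0258430.4 (4Z,6S,7R,8S,10R; ester 2S,3S) | C=C1C(=O)O[C@H]2C[C@@]3(C)OC(=CC3=O)/C(C)=C\[C@H](OC(=O)[C@@]3(C)O[C@H]3C)[C@H]12 | target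

**Step count and risks**

Total steps: 22. Longest linear sequence: 18 (steps 1–5, 7–18 and 22).

Steps most likely to fail:

1. Step 16 (the proposed Heck macrocyclisation). The ring closure may be slower than reduction of the vinylpalladium or oligomerisation, carbopalladation may go to C2, or the face change of the palladium enolate that β-hydride elimination needs may not occur. The fallback uses known reaction types, sets out from 22 and returns at 26. An intramolecular Sonogashira coupling of the terminal ynone with the vinyl iodide (Pd(PPh3)4, CuI, i-Pr2NEt, THF, high dilution) would form the C3–C4 bond and give the ten-membered enynone F1. HF·pyridine would then free the tertiary hydroxyl to give the hydroxy enynone F2. Transannular 5-endo-dig addition of that hydroxyl to the ynone (AuCl(PPh3)/AgOTf, cat.) would build the furanone inside the ring and give 26.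

2. Step 11 (Luche reduction). Facial selectivity of hydride delivery to the C6 ketone may be poor, because the two ring branches at C7 differ only moderately in size. The fallback sets out from 16 and returns at 18. Asymmetric transfer hydrogenation of the ynone with RuCl(p-cymene)[(R,R)-TsDPEN] in i-PrOH would set C6 under catalyst control and give the (6R)-propargylic alcohol F3. Ruthenium-catalysed trans-hydrosilylation ([Cp*Ru(MeCN)3]PF6, Et3SiH) would place silicon on C4, distal to the hydroxyl, and give the Z C4-triethylsilyl allylic alcohol F4. Iododesilylation with N-iodosuccinimide in hexafluoroisopropanol, with retention, would give 18.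

3. Step 15 (furanone formation). The C6 silyl ether may be lost together with the tertiary one, or ring closure may stall at the enaminone. The fallback sets out from 22 and returns at 25, and it replaces the selective deprotection by global deprotection and reprotection. Et2NH followed by 48% aq. HF in MeCN would strip both silyl ethers to the bis-desilylated enaminone F5, which closes under the acid to the C6-hydroxy furanone F6. Selective silylation of the secondary hydroxyl (t-BuMe2SiCl, imidazole, DMF) would then give 25.

**Further compounds**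

F1 | step 16 | ten-membered enynone (C3–C4 bond formed; C10 OSiEt3; C6 OTBS; C11 phosphonate) | O=C1[C@H](P(=O)(OCC)OCC)[C@H]2[C@@H](O[Si](C)(C)C(C)(C)C)/C=C(C)\C#CC(=O)[C@](C)(O[Si](CC)(CC)CC)C[C@@H]2O1
F2 | step 16 | C10 hydroxy enynone | O=C1[C@H](P(=O)(OCC)OCC)[C@H]2[C@@H](O[Si](C)(C)C(C)(C)C)/C=C(C)\C#CC(=O)[C@](C)(O)C[C@@H]2O1
F3 | step 11 | (6R)-propargylic alcohol | O=C1C[C@@H]([C@@H](O)C#CC)[C@H](C[C@@](C)(O[Si](CC)(CC)CC)C(=O)N(C)OC)O1
F4 | step 11 | Z C4-triethylsilyl allylic alcohol | O=C1C[C@@H]([C@@H](O)/C=C(C)\[Si](CC)(CC)CC)[C@H](C[C@@](C)(O[Si](CC)(CC)CC)C(=O)N(C)OC)O1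
F5 | step 15 | bis-desilylated enaminone | O=C1[C@H](P(=O)(OCC)OCC)[C@@H]([C@@H](O)/C=C(C)\I)[C@H](C[C@@](C)(O)C(=O)/C=C/N(CC)CC)O1
F6 | step 15 | C6-hydroxy furanone | O=C1[C@H](P(=O)(OCC)OCC)[C@@H]([C@@H](O)/C=C(C)\I)[C@H](C[C@@]2(C)OC=CC2=O)O1
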